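The route rests on cutting the C3–C1' bond between pyranone ring C of the upper genistein unit and its aryl ring B, which already carries the lower genistein at C3'. Two features are exploited: C1' lies para to O4' on ring B, and C3 is the nucleophilic alpha-carbon of the vinylogous ester in ring C. Ring B therefore enters as a non-aromatic 4-diazocyclohexa-2,5-dienone and ring C in open form as an o-hydroxyaryl enaminone. One rhodium-carbene operation forms C3–C1', aromatizes ring B to the free 4'-phenol and closes ring C, losing N2 and Me2NH. The M axis (C3'–C8'') is set earlier by atroposelective Suzuki–Miyaura coupling.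

Key step: step 7

Assumption: the C3'–C8'' axis (double-primed locants belong to the lower genistein unit), flanked by O4', O7'' and ring oxygen O1'', is taken to hold its configuration up to about 40 °C, so every step after its creation runs at or below that temperature. The SMILES notation cannot show the axis, so the descriptor M stands in the names, and it stays M throughout because C4' outranks C2' and C8a'' outranks C7'' in every intermediate.

Step 1
Reactants: 1 genistein
Product: 2 5,7,4'-tri-O-benzylgenistein
Conditions: BnBr (excess), K2CO3, DMF, 70 °C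
Reagents that add atoms: benzyl bromide, BrCc1ccccc1
Why: Williamson ether synthesis; excess halide in warm DMF should also cap the chelated 5-OH, which must be alkylated so that the next step goes to C8.

Step 2
Reactants: 2 5,7,4'-tri-O-benzylgenistein
Product: 3 8-iodo-5,7,4'-tri-O-benzylgenistein
Conditions: NIS, TFA (cat.), MeCN–CH2Cl2, 0 °C to rt, dark
Reagents that add atoms: N-iodosuccinimide, O=C1CCC(=O)N1I
Why: Electrophilic aromatic iodination with acid-activated NIS should strike the most electron-rich ring and there C8, as is usual for fully O-alkylated 5,7-dioxygenated chromen-4-ones, because C6 is shielded on both sides by benzyloxy groups and the 4-benzyloxyphenyl ring has only one donor.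

Step 3
Reactants: 3 8-iodo-5,7,4'-tri-O-benzylgenistein; 4 2-hydroxyphenylboronic acid
Product: 5 (M)-8-(2-hydroxyphenyl)-5,7,4'-tri-O-benzylgenistein
Conditions: Pd(OAc)2 (cat.), enantiopure sSPhos (sodium 2'-dicyclohexylphosphino-2,6-dimethoxybiphenyl-3-sulfonate, cat.), K3PO4, degassed toluene–H2O, 40 °C
Reagents that add atoms: none
Why: Atroposelective Suzuki–Miyaura coupling of the kind used for axially chiral biphenols: the C3'–C8'' axis is set under catalyst control, a potassium bridge between the ligand sulfonate and the phenolate of the aryl group delivered from 4 ordering the diarylpalladium intermediate before reductive elimination, and the ligand antipode that leads to M is fixed once by ECD or X-ray correlation on 5.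

Step 4
Reactants: 5 (M)-8-(2-hydroxyphenyl)-5,7,4'-tri-O-benzylgenistein
Product: 8 (M)-8-(3-diazo-6-oxocyclohexa-1,4-dien-1-yl)-5,7,4'-tri-O-benzylgenistein (quinone diazide), via nitrosophenol 6 (not isolated), via diazonium nitrate 7 (not isolated)
Conditions: NaNO2 (large excess), aq HCl, 1,4-dioxane–H2O, 0 °C to rt, dark; then aq NaHCO3
Reagents that add atoms: sodium nitrite, [Na+].[O-]N=O
Why: Direct introduction of the diazonium group into a phenol by excess nitrous acid: para-selective C-nitrosation of the only free phenol should give 6, two molecules of NO turn its N=O group into the diazonium nitrate 7, and bicarbonate removes the phenol proton to leave the neutral quinone diazide, while aryl ethers are not nitrosated at this acidity and the cold medium spares the axis.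

Step 5
Reactants: 9 2,4,6-trihydroxyacetophenone
Product: 10 2-hydroxy-4,6-bis(benzyloxy)acetophenone
Conditions: BnBr (2 equiv), K2CO3, acetone, reflux
Reagents that add atoms: benzyl bromide, BrCc1ccccc1
Why: Williamson ether synthesis that should stop at the dibenzyl ether, because the last hydroxyl is hydrogen-bonded to the acetyl carbonyl and is much less nucleophilic.

Step 6
Reactants: 10 2-hydroxy-4,6-bis(benzyloxy)acetophenone
Product: 11 (E)-1-[2-hydroxy-4,6-bis(benzyloxy)phenyl]-3-(dimethylamino)prop-2-en-1-one
Conditions: Me2NCH(OMe)2, toluene, 95 °C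
Reagents that add atoms: N,N-dimethylformamide dimethyl acetal, COC(OC)N(C)C
Why: Enaminone formation by condensation of the methyl ketone with the amide acetal, which should give the thermodynamically preferred E push-pull alkene and leave the chelated phenol untouched.

Step 7
Reactants: 8 (M)-quinone diazide; 11 enaminone
Product: 13 (M)-penta-O-benzylbisoflavolin D (5,7,5'',7'',4'''-pentabenzyl ether with free 4'-OH), via alpha-aryl enaminone 12 (not isolated)
Conditions: Rh2(esp)2 (cat., esp = alpha,alpha,alpha',alpha'-tetramethyl-1,3-benzenedipropanoate), 11 (2 equiv), CH2Cl2, rt, dark, slow addition of 8; then AcOH, rt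
Reagents that add atoms: none
Why: Proposed new method: Rh2(esp)2 should expel N2 from 8 to give an electrophilic quinoid carbene at C1', the push-pull alkene of 11 attacks it through its alpha-carbon (the future C3), the electrons of the carbon–rhodium bond flow into the dienone so that ring B aromatizes to the 4'-phenolate, and a proton shift gives enaminone 12. The closest known reaction types are the dirhodium-catalysed C–H arylation of electron-rich alkenes and heteroarenes with quinone diazides and the domino arylation–annulation of o-hydroxyaryl enaminones with aryl-radical donors to isoflavones, and what is new is their merger in a fragment union. Ring C then closes in AcOH by attack of the chelated phenol oxygen on the enaminone beta-carbon (6-endo-trig oxa-Michael addition, allowed), and loss of Me2NH restores the C2=C3 bond. No stereocentre is created, and the M axis should pass through unchanged because the reacting carbon is meta to C3' and the flask stays at room temperature. The step needs chemoselectivity for carbon attack over O–H insertion, over cyclopropanation of the C2''=C3'' bond and over arylation of the alkoxyarenes, which the far higher nucleophilicity of the enaminone alpha-carbon, the hydrogen-bonded OH of 11, the excess of cheap 11 and the slow addition of 8 should secure. Site selectivity on ring B is built in, since only the diazo carbon, para to the carbonyl oxygen and flanked by two CH groups, can become C1'.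

Step 8
Reactants: 13 (M)-penta-O-benzylbisoflavolin D
Product: 14 (M)-bisoflavolin D
Conditions: H2 (1 atm), Pd/C, THF–MeOH, rt
Reagents that add atoms: none
Why: Catalytic hydrogenolysis of the five aryl benzyl ethers is neutral and runs at room temperature, so no Lewis acid can bridge O4' and O7'' and flatten the axis, and it is stopped at the calculated hydrogen uptake so that the C2=C3 bonds of both pyranones are kept.

Compound list
1 | genistein | O=c1c(-c2ccc(O)cc2)coc2cc(O)cc(O)c12 | starting material
2 | 5,7,4'-tri-O-benzylgenistein | O=c1c(-c2ccc(OCc3ccccc3)cc2)coc2cc(OCc3ccccc3)cc(OCc3ccccc3)c12 | intermediate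
3 | 8-iodo-5,7,4'-tri-O-benzylgenistein | O=c1c(-c2ccc(OCc3ccccc3)cc2)coc2c(I)c(OCc3ccccc3)cc(OCc3ccccc3)c12 | intermediate
4 | 2-hydroxyphenylboronic acid | OB(O)c1ccccc1O | starting material
5 | (M)-8-(2-hydroxyphenyl)-5,7,4'-tri-O-benzylgenistein | O=c1c(-c2ccc(OCc3ccccc3)cc2)coc2c(-c3ccccc3O)c(OCc3ccccc3)cc(OCc3ccccc3)c12 | intermediate
6 | (M)-8-(2-hydroxy-5-nitrosophenyl)-5,7,4'-tri-O-benzylgenistein (not isolated) | O=c1c(-c2ccc(OCc3ccccc3)cc2)coc2c(-c3cc(N=O)ccc3O)c(OCc3ccccc3)cc(OCc3ccccc3)c12 | intermediate
7 | (M)-4-hydroxy-3-(5,7,4'-tri-O-benzylgenistein-8-yl)benzenediazonium nitrate (not isolated) | O=c1c(-c2ccc(OCc3ccccc3)cc2)coc2c(-c3cc([N+]#N)ccc3O)c(OCc3ccccc3)cc(OCc3ccccc3)c12.[O-][N+](=O)[O-] | intermediate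
8 | (M)-8-(3-diazo-6-oxocyclohexa-1,4-dien-1-yl)-5,7,4'-tri-O-benzylgenistein | [N-]=[N+]=C1C=CC(=O)C(c2c(OCc3ccccc3)cc(OCc3ccccc3)c3c(=O)c(-c4ccc(OCc5ccccc5)cc4)coc23)=C1 | intermediate
9 | 2,4,6-trihydroxyacetophenone | CC(=O)c1c(O)cc(O)cc1O | starting material
10 | 2-hydroxy-4,6-bis(benzyloxy)acetophenone | CC(=O)c1c(O)cc(OCc2ccccc2)cc1OCc1ccccc1 | intermediate
11 | (E)-1-[2-hydroxy-4,6-bis(benzyloxy)phenyl]-3-(dimethylamino)prop-2-en-1-one | CN(C)/C=C/C(=O)c1c(O)cc(OCc2ccccc2)cc1OCc1ccccc1 | intermediate
12 | (M)-alpha-aryl enaminone, 2-aryl-3-(dimethylamino)-1-[2-hydroxy-4,6-bis(benzyloxy)phenyl]prop-2-en-1-one with aryl = 4-hydroxy-3-(tri-O-benzylgenistein-8-yl)phenyl (not isolated; push-pull alkene of labile geometry, drawn without it) | CN(C)C=C(C(=O)c1c(O)cc(OCc2ccccc2)cc1OCc1ccccc1)c1ccc(O)c(-c2c(OCc3ccccc3)cc(OCc3ccccc3)c3c(=O)c(-c4ccc(OCc5ccccc5)cc4)coc23)c1 | intermediate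
13 | (M)-penta-O-benzylbisoflavolin D (free 4'-OH) | O=c1c(-c2ccc(O)c(-c3c(OCc4ccccc4)cc(OCc4ccccc4)c4c(=O)c(-c5ccc(OCc6ccccc6)cc5)coc34)c2)coc2cc(OCc3ccccc3)cc(OCc3ccccc3)c12 | intermediate
14 | (M)-bisoflavolin D | O=c1c(-c2ccc(O)c(-c3c(O)cc(O)c4c(=O)c(-c5ccc(O)cc5)coc34)c2)coc2cc(O)cc(O)c12 | target

Total step count: 8. Longest linear sequence: 6 steps (1, 2, 3, 4, 7, 8).

Steps most likely to fail

Step 7. The rhodium carbene may be lost to azine or dimer formation or to O–H insertion into one of the phenols. Liberated amine may also poison the catalyst before the enaminone carbon attacks. The fallback uses known cross-coupling on a preformed chromone, sets out from 5 and 11 and comes back at 13.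
- Para-bromination of the free phenol of 5 with Bu4NBr3 (CH2Cl2–MeOH, 0 °C) should give (M)-8-(5-bromo-2-hydroxyphenyl)-5,7,4'-tri-O-benzylgenistein F1.
- Miyaura borylation (B2pin2, PdCl2(dppf), KOAc, dioxane, lowest workable temperature) should give the corresponding pinacol boronate F2.
- Enaminone 11 is closed with I2 in MeOH at rt to 3-iodo-5,7-bis(benzyloxy)chromen-4-one F3.
- Suzuki–Miyaura coupling of F2 with F3 (Pd(OAc)2, SPhos, K3PO4, THF–H2O, 40 °C) should deliver 13.

Step 4. Nitrogen oxides may nitrate or oxidise the phenol ring, or the sequence may stall at the nitroso stage. The fallback brings the nitrogen in through a quinone, sets out from 5 and comes back at 8.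
- Teuber oxidation with potassium nitrosodisulfonate (KSO3)2NO (acetone–aq KH2PO4, rt) should give the (M)-2-aryl-1,4-benzoquinone F4.
- Tosylhydrazide (MeOH, 0 °C) should condense at the less hindered carbonyl, the one remote from the aryl group, to give the (M)-quinone monotosylhydrazone F5.
- Basic alumina or cold dilute NaOH expels p-toluenesulfinate (Bamford–Stevens-type elimination) to give 8.

Step 3. The ligand may transfer its chirality poorly to an axis flanked only by small oxygen groups, the axis may erode thermally during the coupling, and 4 may protodeboronate. The fallback replaces catalyst control by resolution, sets out from 3 and 4 and comes back at 5.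
- Coupling with achiral SPhos (Pd(OAc)2, K3PO4, toluene–H2O) gives racemic 8-(2-hydroxyphenyl)-5,7,4'-tri-O-benzylgenistein F6.
- (R)-1-Phenylethyl isocyanate (Et3N, cat. DMAP, CH2Cl2, rt) converts the phenol next to the axis into two diastereomeric carbamates.
- Chromatography or crystallisation separates them and gives the (M,R)-carbamate F7. The unwanted diastereomer is equilibrated thermally and recycled.
- K2CO3 in MeOH at rt releases 5.

Further compounds
F1 | step 7 | (M)-8-(5-bromo-2-hydroxyphenyl)-5,7,4'-tri-O-benzylgenistein | O=c1c(-c2ccc(OCc3ccccc3)cc2)coc2c(-c3cc(Br)ccc3O)c(OCc3ccccc3)cc(OCc3ccccc3)c12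
F2 | step 7 | (M)-8-[2-hydroxy-5-(4,4,5,5-tetramethyl-1,3,2-dioxaborolan-2-yl)phenyl]-5,7,4'-tri-O-benzylgenistein | O=c1c(-c2ccc(OCc3ccccc3)cc2)coc2c(-c3cc(B4OC(C)(C)C(C)(C)O4)ccc3O)c(OCc3ccccc3)cc(OCc3ccccc3)c12
F3 | step 7 | 3-iodo-5,7-bis(benzyloxy)chromen-4-one | O=c1c(I)coc2cc(OCc3ccccc3)cc(OCc3ccccc3)c12
F4 | step 4 | (M)-2-(5,7,4'-tri-O-benzylgenistein-8-yl)-1,4-benzoquinone | O=C1C=CC(=O)C(c2c(OCc3ccccc3)cc(OCc3ccccc3)c3c(=O)c(-c4ccc(OCc5ccccc5)cc4)coc23)=C1
F5 | step 4 | (M)-2-(5,7,4'-tri-O-benzylgenistein-8-yl)-1,4-benzoquinone 4-tosylhydrazone | Cc1ccc(cc1)S(=O)(=O)NN=C1C=CC(=O)C(c2c(OCc3ccccc3)cc(OCc3ccccc3)c3c(=O)c(-c4ccc(OCc5ccccc5)cc4)coc23)=C1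
F6 | step 3 | racemic 8-(2-hydroxyphenyl)-5,7,4'-tri-O-benzylgenistein | O=c1c(-c2ccc(OCc3ccccc3)cc2)coc2c(-c3ccccc3O)c(OCc3ccccc3)cc(OCc3ccccc3)c12
F7 | step 3 | (M)-2-(5,7,4'-tri-O-benzylgenistein-8-yl)phenyl N-[(1R)-1-phenylethyl]carbamate | C[C@@H](NC(=O)Oc1ccccc1-c1c(OCc2ccccc2)cc(OCc2ccccc2)c2c(=O)c(-c3ccc(OCc4ccccc4)cc3)coc12)c1ccccc1
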